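Every Sbt charged stays somewhere, so what the readings of Imd3 and Sbt.Rea lack at the end is either still waiting or lost to a side path.

| flask | Sbt | Rea | remark | time |
|---|---|---|---|---|
| teal | 0.10 M | 0.30 M | run made earlier |  |
| red | 0.050 M | 0.30 M | run made earlier |  |
| violet | 0.075 M | 0.30 M | run made earlier |  |
| amber | 0.10 M | 0.45 M | run made earlier |  |
| beta | 0.10 M | 0.300 M | everything together at the start | 20 h |
| eta | 0.10 M | 0.300 M (fed, over 8.0 h) | all else is in the flask from the start; the feed brings no volume worth counting | 20 h |
| alpha | 0.10 M (fed, over 8.0 h) | 0.300 M | all else is in the flask from the start; the feed brings no volume worth counting | 20 h |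

- teal (time / h: Imd3 / %, Sbt.Rea / %): 2.00: 22, 17; 5.00: 45, 6; 10.0: 64, 4; 15.0: 70, 3; 20.0: 73, 1
- red (time / h: Imd3 / %, Sbt.Rea / %): 5.00: 57, 10; 10.0: 75, 4; 15.0: 86, 2; 20.0: 85, 0; 25.0: 86, 0
- violet (time / h: Imd3 / %, Sbt.Rea / %): 2.00: 25, 17; 4.00: 42, 13; 6.00: 54, 8; 12.0: 74, 2; 25.0: 75, 1
- amber (time / h: Imd3 / %, Sbt.Rea / %): 5.00: 68, 6; 10.0: 77, 2; 15.0: 80, 0; 20.0: 79, 1; 25.0: 82, 5

(standard deviation of a reading: 2 percentage points)

- which flask leads in amount of Imd3, in percent of the Sbt charged ("all alike" within 1.5 percentage points) (beta / eta / alpha / all alike)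
- how much Imd3 is there at the end, in percent of the Sbt charged: beta
- how much Imd3 is there at the end, in percent of the Sbt charged: eta
- how much Imd3 is there at the end, in percent of the Sbt charged: alpha



We order the flask by lives, fastest first. In teal, Sbt.Rea falls with a life of about 2.88 h, read between its first two readings. Sbt has a life of about 4.05 h, read from what has appeared by 2.00 h. A scatter of 2 percentage points on the reading of 6 % can turn that order, so we treat the two lives as of like size. Sbt.Rea is then a sizeable pool: teal reads 17 % of it at 2.00 h. As our working assumption, we let the share of Sbt lost follow [Sbt]/[Rea].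

In a batch flask that ratio falls from its charged value to zero, so its mean is about half the charged one. This gives our carried quantity, the loss coefficient, a selectivity factor: the share of Sbt lost per unit of mean [Sbt]/[Rea]. From teal:

loss coefficient = 1.62

Red reads 1.68, violet 2.00, amber 1.62.

The next rung is the feed, longer than the life of Sbt. So we expect [Sbt] in alpha to stay well under its full charge. We go round twice. Rea falls as Imd3 forms, two Rea to each:

mean [Sbt] over the feed = 0.0285 M

first round, full Rea: loss = 15.4 %

mean [Rea] then = 0.215 M

second round: loss = 21.5 %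

The last rung is the run itself. We reckon 5.18 % of the Sbt still undecided at 20 h, so:

alpha: Imd3 = 74.5 %

Beta repeats teal, about 73 %. In eta the ratio starts above its charged value, so we place eta lowest. Our alpha stands above beta by 1.5 points, less than the margin of 1.5 points, and beta rests on one reading with a scatter of 2 points. So we call alpha and beta a tie.

The forecast put alpha first, where we see a tie, and higher than we did, at 80 %, with beta at 74 % and eta at 50 %, saying “Rea is starved early while Sbt is high”.

The flasks give: alpha leads, with beta 71.2 %, eta 61.0 %, alpha 74.4 %.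

    Sbt + Rea → Sbt.Rea (k = 2.00 /M/h)
    Sbt + Rea → Imd2 (k = 0.190 /M/h)
    Rea + Sbt.Rea → Imd3 (k = 2.80 /M/h)
    Rea + Imd2 → Imd3 (k = 0.880 /M/h)
    Sbt + Sbt.Rea → Sdp (k = 6.80 /M/h)
    Sbt ⇌ Imd (K = 0.710, k = 0.840 /h)

Taking the step to Sdp away lifts eta from 61.0 % to 90.1 %, so that step is the main reason for its shortfall, 75 % of what is missing. With 1.62, our rounds gave alpha a loss of 21.5 %, and alpha holds 19.7 % of Sdp at 200 h. Run to where it returns itself, the same loop for the alpha recipe with 0.12 M of Rea gives a loss of 58.7 %. That flask, still unfinished at 20.0 h, holds 43.5 % of Sdp and 28.3 % of Imd3.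

The runs are calculated for substances that don't exist; noise was put on by code.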